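The plain chemist at the board reads the runs as one step. Substrate falls at a mean 0.323 h⁻¹ in each run, and she counts every bit of substrate lost as product. She points to amber at 4.00 h, where the readings of product 73% and substrate 27%, each with its scatter of 1.5 percentage points, add up to 100%.

| flask | substrate | partner | remark | time |
|---|---|---|---|---|
| red | 0.27 M | 0.24 M | run made earlier |  |
| ochre | 0.27 M | 0.59 M | run made earlier |  |
| amber | 0.27 M | 1.3 M | run made earlier |  |
| east | 0.27 M | 1.20 M |  | 2.5 h |
| south | 0.27 M | 0.297 M |  | 5.0 h |

| run | time / h | product / % | substrate / % |
|---|---|---|---|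
| red | 1.00 | 4 | 73 |
| red | 2.00 | 11 | 51 |
| red | 3.00 | 26 | 38 |
| red | 4.00 | 32 | 25 |
| red | 5.00 | 41 | 21 |
| ochre | 0.417 | 2 | 88 |
| ochre | 1.33 | 11 | 63 |
| ochre | 2.50 | 34 | 42 |
| ochre | 4.00 | 64 | 26 |
| ochre | 5.00 | 75 | 22 |
| amber | 0.417 | 1 | 86 |
| amber | 1.33 | 22 | 63 |
| amber | 2.50 | 49 | 41 |
| amber | 4.00 | 73 | 27 |
| amber | 5.00 | 80 | 17 |

(readings scatter by 1.5 percentage points)

- which one finishes higher in amount of product, in percent of the substrate charged ("neither" within 2 percentage points) (east / south / neither)
- amount of product at the end, in percent of the substrate charged, east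
- amount of product at the end, in percent of the substrate charged, south



Her view gives east 55.4% and south 80.1%.

Her colleague answers with red at 5.00 h, where product 41% and substrate 21% leave a gap of 38.0% of the charge. Product, he says, is fed from that gap by partner. My own reckoning follows him, with curves replaced by their means and one partner spent per product. Between two readings, I divide the product made per hour by the mean gap and the mean c_partner. Red from 3.00 h to 5.00 h reads 1.36 M⁻¹ h⁻¹, and amber from 1.33 h to 2.50 h reads 1.53 M⁻¹ h⁻¹. Their mean, 1.44 M⁻¹ h⁻¹, is the capture constant.

Multiplied by c_partner, lowered by 0.0675 M for mean use, it gives a pseudo-first-order capture rate. That rate is 1.64 h⁻¹ in east, faster than substrate's, and 0.331 h⁻¹ in south, level with it. Two steps in a row at these rates give me east 44.8% and south 48.6%.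

The forecast, on his side with its own numbers, says east 47%, south 50%, and south higher: “South is slightly ahead, but the margin is narrow.”

The flasks give east 49.4% and south 48.9%, so the answer is neither, within the margin of 2 points. Her numbers fail for both flasks at the asked times, but her sum stands in east left until 25.0 h, where product is >99.9%, substrate 0.0203% and open intermediate 0%.

    substrate → open intermediate (k = 0.340 h⁻¹)
    partner → second intermediate (k = 0.170 h⁻¹)
    open intermediate + second intermediate → product (k = 9.60 M⁻¹ h⁻¹)
    partner → decomposed reagent (k = 0.0350 h⁻¹)

In east, open intermediate has a capture half-life of 0.45 h at 1.09 h, shorter than substrate's 2.0 h at 2.50 h; ln(2) over my capture rate gives 0.423 h. East ends with 7.82% open intermediate, and south, where my two rates stood level, with 32.9%.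

Read east at 1.0 h, and the same capture rate gives 14.6% product. The flask holds 11.8%, below the reckoning there, while at 2.5 h it stood above.

(The readings stem from a simulated flask from invented constants; noise was put on by code.)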